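**Retrosynthetic overview**

1. Target ⇒ hydroxy lactone with free 8-OH plus the (S)-acetonide acid; the C8 ester is made late and the acetonide is hydrolysed last.
2. Lactone (ring B, formed last) ⇒ 6-hydroxy ester by 6,12-lactonisation, as in costunolide formation. Ten-membered carbocycle (ring A, formed first) ⇒ open chain by cutting C6–C7, the bond that closes farnesyl diphosphate to the germacrane ring. In the forward sense the (Z)-enal carbon C6 is attacked by C7 of an allylindium that zerovalent palladium and InI release from a vinyl epoxide; the epoxide opening also uncovers the 8-OH.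
3. Open chain ⇒ (Z)-2-iodo enoate (C1–C6, C10, C14) plus epoxy aldehyde (C7–C9, C11–C13) by a C9–C10 alkenylchromium addition; C9 is then inverted and acetylated in one Mitsunobu step.
4. Iodo enoate ⇒ nerol (the Z-C4=C5 olefin is bought). Epoxy aldehyde ⇒ ethyl 2-(bromomethyl)acrylate by Arbuzov, Horner–Wadsworth–Emmons and Sharpless epoxidation (sets C8).
5. Ring order: ring A (carbocycle), then ring B (lactone), both in one flask.

Assumption: the SMILES gives the absolute configuration; germacrane numbering (C1–C15) is used for positions; compounds 7, 9 and 19 are bought.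

**Route**

Step 1
Reactants: 1 nerol, (2Z)-3,7-dimethylocta-2,6-dien-1-ol
Product: 2 neryl triethylsilyl ether, {[(2Z)-3,7-dimethylocta-2,6-dien-1-yl]oxy}(triethyl)silane
Conditions: Et3SiCl, imidazole, CH2Cl2, 0 °C
Reagents that add atoms: chlorotriethylsilane, CC[Si](Cl)(CC)CC
Why: Silyl ether formation masks the C6 hydroxyl with a group that the later Swern conditions oxidise directly; no stereocentre is formed.

Step 2
Reactants: 2 neryl triethylsilyl ether
Product: 3 (4Z)-4-methyl-6-[(triethylsilyl)oxy]hex-4-enal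
Conditions: O3 (1.0 equiv), CH2Cl2, −78 °C; then Me2S, −78 → 23 °C
Reagents that add atoms: ozone, [O-][O+]=O
Why: Chemoselective ozonolysis, because the distal electron-rich trisubstituted olefin reacts faster than the C4=C5 olefin that is inductively deactivated by the allylic silyloxy group, so the Z geometry from nerol is kept.

Step 3
Reactants: 3 (4Z)-4-methyl-6-[(triethylsilyl)oxy]hex-4-enal; 4 methyl (triphenyl-λ5-phosphanylidene)acetate
Product: 6 methyl (2Z,6Z)-2-iodo-6-methyl-8-[(triethylsilyl)oxy]octa-2,6-dienoate, via iodo ylide 5 (not isolated)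
Conditions: 4, N-iodosuccinimide, CH2Cl2, −20 °C, 30 min; then 3, −20 → 23 °C
Reagents that add atoms: N-iodosuccinimide, O=C1CCC(=O)N1I
Why: One-pot ylide iodination and Wittig olefination, in which the stabilised iodo ylide places iodine cis to the alkyl chain (Z) and so fixes the later C1=C10 geometry.

Step 4
Reactants: 7 ethyl 2-(bromomethyl)prop-2-enoate
Product: 8 ethyl 2-[(diethoxyphosphoryl)methyl]prop-2-enoate
Conditions: P(OEt)3, neat, 90 °C
Reagents that add atoms: triethyl phosphite, CCOP(OCC)OCC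
Why: Michaelis–Arbuzov reaction of a reactive allylic bromide gives the allylic phosphonate; no stereocentre.

Step 5
Reactants: 8 ethyl 2-[(diethoxyphosphoryl)methyl]prop-2-enoate; 9 [(tert-butyldimethylsilyl)oxy]acetaldehyde
Product: 11 ethyl (3E)-5-hydroxy-2-methylidenepent-3-enoate, via silyl ether 10 (not isolated)
Conditions: NaH, THF, 0 °C; then 9, 0 → 23 °C; then 1 M aq HCl, 23 °C; product used at once
Reagents that add atoms: none
Why: Horner–Wadsworth–Emmons olefination at the α-carbon of the allylic phosphonate gives the (E)-configured 2-carboethoxy diene and the acid work-up removes the primary silyl ether; no stereocentre.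

Step 6
Reactants: 11 ethyl (3E)-5-hydroxy-2-methylidenepent-3-enoate
Product: 12 ethyl 2-[(2R,3R)-3-(hydroxymethyl)oxiran-2-yl]prop-2-enoate
Conditions: Ti(OiPr)4 (10 mol%), D-(−)-diethyl tartrate (12 mol%), tBuOOH, 4 Å molecular sieves, CH2Cl2, −20 °C
Reagents that add atoms: tert-butyl hydroperoxide, CC(C)(C)OO
Why: Sharpless asymmetric epoxidation of the (E)-allylic alcohol, where the D-(−)-tartrate complex delivers oxygen to the face that gives the (2R,3R)-epoxide and so fixes C8 (the C7 centre is erased later).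

Step 7
Reactants: 12 ethyl 2-[(2R,3R)-3-(hydroxymethyl)oxiran-2-yl]prop-2-enoate
Product: 13 ethyl 2-[(2R,3S)-3-formyloxiran-2-yl]prop-2-enoate
Conditions: TEMPO (10 mol%), PhI(OAc)2, CH2Cl2, 23 °C
Reagents that add atoms: none
Why: Oxoammonium (TEMPO) oxidation of the primary alcohol stops at the aldehyde without base, so the epoxy aldehyde does not epimerise.

Step 8
Reactants: 6 methyl (2Z,6Z)-2-iodo-6-methyl-8-[(triethylsilyl)oxy]octa-2,6-dienoate; 13 ethyl 2-[(2R,3S)-3-formyloxiran-2-yl]prop-2-enoate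
Product: 14 methyl (2E,6Z)-2-[(R)-{(2R,3R)-3-[3-ethoxy-3-oxoprop-1-en-2-yl]oxiran-2-yl}(hydroxy)methyl]-6-methyl-8-[(triethylsilyl)oxy]octa-2,6-dienoate
Conditions: CrCl2 (4 equiv), NiCl2 (2 mol%), DMSO, 23 °C
Reagents that add atoms: none
Why: Nozaki–Hiyama–Kishi coupling, in which zerovalent nickel inserts into the C–I bond, the alkenylchromium keeps the olefin geometry (C2 cis to C9) and adds to the epoxy aldehyde under Felkin–Anh control to give the anti carbinol, which is the C9 epimer of the target.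

Step 9
Reactants: 14 (the anti carbinol)
Product: 15 methyl (2E,6Z)-2-[(S)-(acetyloxy){(2S,3R)-3-[3-ethoxy-3-oxoprop-1-en-2-yl]oxiran-2-yl}methyl]-6-methyl-8-[(triethylsilyl)oxy]octa-2,6-dienoate
Conditions: PPh3 and DIAD premixed, then 14, AcOH, toluene, 0 → 23 °C
Reagents that add atoms: acetic acid, CC(=O)O
Why: Mitsunobu reaction, where SN2 attack of acetate on the oxyphosphonium inverts C9 to the target configuration and installs the 9-acetate at once, direct substitution being favoured because the SN2′ terminus C1 is substituted.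

Step 10
Reactants: 15 (the 9-acetate)
Product: 16 methyl (2E,6Z)-2-[(S)-(acetyloxy){(2S,3R)-3-[3-ethoxy-3-oxoprop-1-en-2-yl]oxiran-2-yl}methyl]-6-methyl-8-oxoocta-2,6-dienoate
Conditions: (COCl)2, DMSO, CH2Cl2, −78 → −40 °C; then Et3N, −78 → −20 °C
Reagents that add atoms: none
Why: Swern oxidation applied directly to the primary triethylsilyl ether, in which the chlorosulfonium reagent cleaves the unhindered Si–O bond and the alkoxysulfonium ylide collapses cold to the (Z)-enal without Z-to-E drift.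

Step 11
Reactants: 16 (the enal vinyl epoxide)
Product: 18 methyl (3aR,4S,5S,6E,10Z,11aR)-5-(acetyloxy)-4-hydroxy-10-methyl-3-methylidene-2-oxo-2,3,3a,4,5,8,9,11a-octahydrocyclodeca[b]furan-6-carboxylate, via hydroxy ester 17 (not isolated)
Conditions: Pd(PPh3)4 (10 mol%), InI (2.5 equiv), THF/DMPU 4:1, 16 added over 10 h (3 mM), 23 °C; then aq NH4Cl; then p-TsOH·H2O (cat.), CH2Cl2, 23 °C
Reagents that add atoms: none
Why: Proposed new method: zerovalent palladium ionises the vinyl epoxide to a 2-(ethoxycarbonyl)allylpalladium alkoxide, monovalent indium (InI) reduces it to a nucleophilic allylindium, and this adds through C7 to the tethered (Z)-enal carbon C6 (the C6–C7 union that closes farnesyl diphosphate to the germacrane ring), after which the 6-hydroxyl closes onto C12 as in costunolide formation; C8 is fixed, C7 is expected to be set by delivery of the aldehyde to the allyl face syn to the C8 indium alkoxide with C8–H in the allyl plane (allylic strain), and C6 by a chair transition state with the ring chain anti across the new bond (6,7-trans lactone); the closest known reactions are the intermolecular Pd/InI allylation of aldehydes by vinyl epoxides and the palladium-catalysed umpolung macrocyclisation of an allylic chloride onto an aldehyde to a ten-membered germacrene ring.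

Step 12
Reactants: 19 (2R)-3-bromo-2-hydroxy-2-methylpropanoic acid
Product: 21 (2S)-2,3-dihydroxy-2-methylpropanoic acid, via glycidate salt 20 (not isolated)
Conditions: NaOH (2.5 equiv), H2O, 0 → 60 °C; then HCl to pH 2
Reagents that add atoms: sodium hydroxide, [Na+].[OH-]
Why: Intramolecular Williamson epoxide closure followed by SN2 opening by hydroxide at the primary carbon never touches the quaternary centre, so the R bromo acid gives the S diol acid (only the priorities change).

Step 13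
Reactants: 21 (2S)-2,3-dihydroxy-2-methylpropanoic acid
Product: 22 methyl (4S)-2,2,4-trimethyl-1,3-dioxolane-4-carboxylate
Conditions: Me2C(OMe)2, MeOH, p-TsOH (cat.), 50 °C
Reagents that add atoms: 2,2-dimethoxypropane, COC(C)(C)OC; methanol, CO
Why: Fischer esterification and acid-catalysed transketalisation in one pot protect the acid and the 1,2-diol without touching the stereocentre.

Step 14
Reactants: 22 methyl (4S)-2,2,4-trimethyl-1,3-dioxolane-4-carboxylate
Product: 23 (4S)-2,2,4-trimethyl-1,3-dioxolane-4-carboxylic acid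
Conditions: LiOH, THF/H2O, 0 → 23 °C; then 1 M HCl to pH 3, 0 °C
Reagents that add atoms: lithium hydroxide, [Li+].[OH-]
Why: Saponification of the methyl ester, with cold mild acidification that keeps the acetonide; the quaternary stereocentre cannot epimerise.

Step 15
Reactants: 18 (the hydroxy lactone); 23 (4S)-2,2,4-trimethyl-1,3-dioxolane-4-carboxylic acid
Product: 25 methyl (3aS,4S,5S,6E,10Z,11aR)-5-(acetyloxy)-10-methyl-3-methylidene-2-oxo-4-{[(4S)-2,2,4-trimethyl-1,3-dioxolane-4-carbonyl]oxy}-2,3,3a,4,5,8,9,11a-octahydrocyclodeca[b]furan-6-carboxylate, via mixed anhydride 24 (not isolated)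
Conditions: 23, 2,4,6-trichlorobenzoyl chloride, Et3N, THF, 23 °C; then 18, DMAP, toluene, 23 °C
Reagents that add atoms: none
Why: Yamaguchi esterification, in which the mixed anhydride and DMAP acylate the hindered secondary 8-OH with retention at C8 and at the quaternary centre of the acid.

Step 16
Reactants: 25 (the acetonide-protected target)
Product: 26 CNP0197537.1, methyl (3aS,4S,5S,6E,10Z,11aR)-5-(acetyloxy)-4-{[(2S)-2,3-dihydroxy-2-methylpropanoyl]oxy}-10-methyl-3-methylidene-2-oxo-2,3,3a,4,5,8,9,11a-octahydrocyclodeca[b]furan-6-carboxylate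
Conditions: AcOH/THF/H2O 3:1:1, 45 °C
Reagents that add atoms: none
Why: Acid-catalysed acetonide hydrolysis in aqueous acetic acid leaves the acetate, the α-methylene lactone and both olefins untouched, and no stereocentre changes.

**Compound list**

1 | nerol, (2Z)-3,7-dimethylocta-2,6-dien-1-ol | OC/C=C(C)\CCC=C(C)C | starting material
2 | {[(2Z)-3,7-dimethylocta-2,6-dien-1-yl]oxy}(triethyl)silane | CC[Si](CC)(CC)OC/C=C(C)\CCC=C(C)C | intermediate
3 | (4Z)-4-methyl-6-[(triethylsilyl)oxy]hex-4-enal | CC[Si](CC)(CC)OC/C=C(C)\CCC=O | intermediate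
4 | methyl (triphenyl-λ5-phosphanylidene)acetate | COC(=O)C=P(c1ccccc1)(c1ccccc1)c1ccccc1 | starting material
5 | methyl iodo(triphenyl-λ5-phosphanylidene)acetate (iodo ylide) | COC(=O)C(I)=P(c1ccccc1)(c1ccccc1)c1ccccc1 | intermediate
6 | methyl (2Z,6Z)-2-iodo-6-methyl-8-[(triethylsilyl)oxy]octa-2,6-dienoate | CC[Si](CC)(CC)OC/C=C(C)\CC/C=C(\I)C(=O)OC | intermediate
7 | ethyl 2-(bromomethyl)prop-2-enoate | C=C(CBr)C(=O)OCC | starting material
8 | ethyl 2-[(diethoxyphosphoryl)methyl]prop-2-enoate | C=C(CP(=O)(OCC)OCC)C(=O)OCC | intermediate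
9 | [(tert-butyldimethylsilyl)oxy]acetaldehyde | O=CCO[Si](C)(C)C(C)(C)C | starting material
10 | ethyl (3E)-5-[(tert-butyldimethylsilyl)oxy]-2-methylidenepent-3-enoate | C=C(/C=C/CO[Si](C)(C)C(C)(C)C)C(=O)OCC | intermediate
11 | ethyl (3E)-5-hydroxy-2-methylidenepent-3-enoate | C=C(/C=C/CO)C(=O)OCC | intermediate
12 | ethyl 2-[(2R,3R)-3-(hydroxymethyl)oxiran-2-yl]prop-2-enoate | OC[C@H]1O[C@@H]1C(=C)C(=O)OCC | intermediate
13 | ethyl 2-[(2R,3S)-3-formyloxiran-2-yl]prop-2-enoate | O=C[C@H]1O[C@@H]1C(=C)C(=O)OCC | intermediate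
14 | methyl (2E,6Z)-2-[(R)-{(2R,3R)-3-[3-ethoxy-3-oxoprop-1-en-2-yl]oxiran-2-yl}(hydroxy)methyl]-6-methyl-8-[(triethylsilyl)oxy]octa-2,6-dienoate | CC[Si](CC)(CC)OC/C=C(C)\CC/C=C(/C(=O)OC)[C@@H](O)[C@H]1O[C@@H]1C(=C)C(=O)OCC | intermediate
15 | methyl (2E,6Z)-2-[(S)-(acetyloxy){(2S,3R)-3-[3-ethoxy-3-oxoprop-1-en-2-yl]oxiran-2-yl}methyl]-6-methyl-8-[(triethylsilyl)oxy]octa-2,6-dienoate | CC[Si](CC)(CC)OC/C=C(C)\CC/C=C(/C(=O)OC)[C@H](OC(C)=O)[C@H]1O[C@@H]1C(=C)C(=O)OCC | intermediate
16 | methyl (2E,6Z)-2-[(S)-(acetyloxy){(2S,3R)-3-[3-ethoxy-3-oxoprop-1-en-2-yl]oxiran-2-yl}methyl]-6-methyl-8-oxoocta-2,6-dienoate | O=C/C=C(C)\CC/C=C(/C(=O)OC)[C@H](OC(C)=O)[C@H]1O[C@@H]1C(=C)C(=O)OCC | intermediate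
17 | methyl (1E,5Z,7R,8S,9S,10S)-10-(acetyloxy)-8-(3-ethoxy-3-oxoprop-1-en-2-yl)-7,9-dihydroxy-5-methylcyclodeca-1,5-diene-1-carboxylate | O[C@@H]1/C=C(/C)CC/C=C(/C(=O)OC)[C@H](OC(C)=O)[C@@H](O)[C@H]1C(=C)C(=O)OCC | intermediate
18 | methyl (3aR,4S,5S,6E,10Z,11aR)-5-(acetyloxy)-4-hydroxy-10-methyl-3-methylidene-2-oxo-2,3,3a,4,5,8,9,11a-octahydrocyclodeca[b]furan-6-carboxylate | C=C1C(=O)O[C@@H]2/C=C(/C)CC/C=C(/C(=O)OC)[C@H](OC(C)=O)[C@@H](O)[C@@H]12 | intermediate
19 | (2R)-3-bromo-2-hydroxy-2-methylpropanoic acid | OC(=O)[C@@](C)(O)CBr | starting material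
20 | sodium (2S)-2-methyloxirane-2-carboxylate | [Na+].[O-]C(=O)[C@]1(C)CO1 | intermediate
21 | (2S)-2,3-dihydroxy-2-methylpropanoic acid | OC(=O)[C@@](C)(O)CO | intermediate
22 | methyl (4S)-2,2,4-trimethyl-1,3-dioxolane-4-carboxylate | COC(=O)[C@]1(C)COC(C)(C)O1 | intermediate
23 | (4S)-2,2,4-trimethyl-1,3-dioxolane-4-carboxylic acid | OC(=O)[C@]1(C)COC(C)(C)O1 | intermediate
24 | (4S)-2,2,4-trimethyl-1,3-dioxolane-4-carboxylic 2,4,6-trichlorobenzoic anhydride | O=C(OC(=O)[C@]1(C)COC(C)(C)O1)c1c(Cl)cc(Cl)cc1Cl | intermediate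
25 | methyl (3aS,4S,5S,6E,10Z,11aR)-5-(acetyloxy)-10-methyl-3-methylidene-2-oxo-4-{[(4S)-2,2,4-trimethyl-1,3-dioxolane-4-carbonyl]oxy}-2,3,3a,4,5,8,9,11a-octahydrocyclodeca[b]furan-6-carboxylate | C=C1C(=O)O[C@@H]2/C=C(/C)CC/C=C(/C(=O)OC)[C@H](OC(C)=O)[C@@H](OC(=O)[C@]3(C)COC(C)(C)O3)[C@@H]12 | intermediate
26 | CNP0197537.1, methyl (3aS,4S,5S,6E,10Z,11aR)-5-(acetyloxy)-4-{[(2S)-2,3-dihydroxy-2-methylpropanoyl]oxy}-10-methyl-3-methylidene-2-oxo-2,3,3a,4,5,8,9,11a-octahydrocyclodeca[b]furan-6-carboxylate | C=C1C(=O)O[C@@H]2/C=C(/C)CC/C=C(/C(=O)OC)[C@H](OC(C)=O)[C@@H](OC(=O)[C@@](C)(O)CO)[C@@H]12 | target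

**Step count and risks**

Total step count: 16. Longest linear sequence: 10 steps (steps 4–11, 15 and 16, from compound 7). The nerol branch (steps 1–3) joins at step 8 and the side-chain branch (steps 12–14) joins at step 15.

The three steps most likely to fail:

Step 11 is the weakest. The sense of induction at C6 and C7 in a ten-membered transition state is predicted, not known. The C8 indium alkoxide sits next to the 9-acetate, so an acyl shift is possible, and it could also close the 8,12-lactone or a dihydrofuran. The fallback sets out from 15. MgBr2·OEt2 opens the vinyl epoxide in the SN2′ sense to methyl (2E,6Z)-2-[(1S,2S,3Z)-1-(acetyloxy)-4-(bromomethyl)-5-ethoxy-2-hydroxy-5-oxopent-3-en-1-yl]-6-methyl-8-[(triethylsilyl)oxy]octa-2,6-dienoate F1. Et3SiOTf and 2,6-lutidine cap the 8-OH to give the bis-silyl ether F2. The Swern conditions of step 10 oxidise only the primary silyl ether to the bromo enal F3. CrCl2 in THF at high dilution (intramolecular Nozaki–Hiyama allylation through an allylchromium, then acid work-up) closes both rings to the 8-O-silyl lactone F4. HF·pyridine frees the 8-OH and the route is rejoined at 18.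

Step 8 is the second risk. Zerovalent nickel may ionise the vinyl epoxide of 13 as well as the C–I bond, and the Felkin ratio may be modest. The fallback sets out from 11. MnO2 gives ethyl (3E)-2-methylidene-5-oxopent-3-enoate F5. The same CrCl2/NiCl2 coupling with 6, now with no epoxide present, gives the racemic bis-allylic alcohol F6. A Sharpless kinetic resolution (Ti(OiPr)4, D-(−)-diisopropyl tartrate, tBuOOH, stopped near half conversion) epoxidises the fast enantiomer to the erythro epoxy alcohol, which is 14, where the route is rejoined.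

Step 9 is the third risk. SN2′ attack, epoxide participation, or addition of free PPh3 to the vinyl epoxide could compete with clean inversion. The fallback sets out from 14. Dess–Martin periodinane gives the epoxy ketone F7. Reagent-controlled 1,2-reduction with (S)-Me-CBS and catecholborane at −78 °C gives the (9S)-alcohol F8. Ac2O, pyridine and DMAP then give 15, where the route is rejoined.

**Further compounds**

F1 | step 11 | methyl (2E,6Z)-2-[(1S,2S,3Z)-1-(acetyloxy)-4-(bromomethyl)-5-ethoxy-2-hydroxy-5-oxopent-3-en-1-yl]-6-methyl-8-[(triethylsilyl)oxy]octa-2,6-dienoate | CC[Si](CC)(CC)OC/C=C(C)\CC/C=C(/C(=O)OC)[C@H](OC(C)=O)[C@@H](O)/C=C(\CBr)C(=O)OCC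
F2 | step 11 | methyl (2E,6Z)-2-[(1S,2S,3Z)-1-(acetyloxy)-4-(bromomethyl)-5-ethoxy-5-oxo-2-[(triethylsilyl)oxy]pent-3-en-1-yl]-6-methyl-8-[(triethylsilyl)oxy]octa-2,6-dienoate | CC[Si](CC)(CC)OC/C=C(C)\CC/C=C(/C(=O)OC)[C@H](OC(C)=O)[C@@H](O[Si](CC)(CC)CC)/C=C(\CBr)C(=O)OCC
F3 | step 11 | methyl (2E,6Z)-2-[(1S,2S,3Z)-1-(acetyloxy)-4-(bromomethyl)-5-ethoxy-5-oxo-2-[(triethylsilyl)oxy]pent-3-en-1-yl]-6-methyl-8-oxoocta-2,6-dienoate | O=C/C=C(C)\CC/C=C(/C(=O)OC)[C@H](OC(C)=O)[C@@H](O[Si](CC)(CC)CC)/C=C(\CBr)C(=O)OCC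
F4 | step 11 | methyl (3aS,4S,5S,6E,10Z,11aR)-5-(acetyloxy)-10-methyl-3-methylidene-2-oxo-4-[(triethylsilyl)oxy]-2,3,3a,4,5,8,9,11a-octahydrocyclodeca[b]furan-6-carboxylate | C=C1C(=O)O[C@@H]2/C=C(/C)CC/C=C(/C(=O)OC)[C@H](OC(C)=O)[C@@H](O[Si](CC)(CC)CC)[C@@H]12
F5 | step 8 | ethyl (3E)-2-methylidene-5-oxopent-3-enoate | C=C(/C=C/C=O)C(=O)OCC
F6 | step 8 | methyl (2E,6Z)-2-[(2E)-4-(ethoxycarbonyl)-1-hydroxypenta-2,4-dien-1-yl]-6-methyl-8-[(triethylsilyl)oxy]octa-2,6-dienoate (racemic) | CC[Si](CC)(CC)OC/C=C(C)\CC/C=C(/C(=O)OC)C(O)/C=C/C(=C)C(=O)OCC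
F7 | step 9 | methyl (2E,6Z)-2-{(2S,3R)-3-[3-ethoxy-3-oxoprop-1-en-2-yl]oxirane-2-carbonyl}-6-methyl-8-[(triethylsilyl)oxy]octa-2,6-dienoate | CC[Si](CC)(CC)OC/C=C(C)\CC/C=C(/C(=O)OC)C(=O)[C@H]1O[C@@H]1C(=C)C(=O)OCC
F8 | step 9 | methyl (2E,6Z)-2-[(S)-{(2R,3R)-3-[3-ethoxy-3-oxoprop-1-en-2-yl]oxiran-2-yl}(hydroxy)methyl]-6-methyl-8-[(triethylsilyl)oxy]octa-2,6-dienoate | CC[Si](CC)(CC)OC/C=C(C)\CC/C=C(/C(=O)OC)[C@H](O)[C@H]1O[C@@H]1C(=C)C(=O)OCC
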